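**Plan**
1. Ring numbering: C1 ketone, C2 (bearing C7H2OH), C3, C4 (propanoate), C5 (isopropyl), C6 (4-hydroxytiglate ester); the target is (4S,5S,6R).
2. Retrosynthesis: the C4–O and C6–O acyl bonds and then the C6–O bond are removed; the ring is opened at C2=C3, which works because C2 carries only the exocyclic C7 and C3 only hydrogen, so this enone bond unfolds into an α-methylene ketone (C1–C2(=CH2)–C7) and a vinyl group on the C4 carbinol.
3. The acyclic dienone is cut at C1–C2 (Weinreb amide plus 2-lithioallyl silyl ether), at C5–isopropyl (cuprate addition) and at the enoate double bond C5=C6 (Wittig), which leads back to (S)-but-3-ene-1,2-diol.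
4. Forward: the chain C3–C4–C5–C6–C1 is built linearly, C2/C7 are attached, the only ring is closed by metathesis, C6 is oxygenated, and the two esters are installed before global desilylation.
5. Stereochemistry: C4 comes from the chiral-pool diol; C5 from cuprate addition anti to the C4 ether; C6 from epoxidation of the ring silyl dienol ether on the face opposite the C5 isopropyl group; the side-chain E-alkene from a stabilised ylide.

Key step: step 8

Remark: PMB = 4-methoxybenzyl, TBS = tert-butyldimethylsilyl; ring numbering as above is kept for all cyclic intermediates. The CIP letters at C4 and C5 change in some intermediates (8, 16–18, 21) only because neighbour priorities change; the spatial arrangement never changes and the SMILES strings are authoritative. Metal alkoxides or carboxylates that are merely protonated at work-up are not numbered.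
Assumption: (S)-but-3-ene-1,2-diol is bought enantiopure.

**Step 1**
Reactants: 1 (S)-but-3-ene-1,2-diol
Product: 2 (4S)-2-(4-methoxyphenyl)-4-vinyl-1,3-dioxolane (both acetal epimers)
Conditions: 4-MeOC6H4CH(OMe)2, PPTS (cat.), CH2Cl2, rt
Reagents that add atoms: 4-methoxybenzaldehyde dimethyl acetal, COc1ccc(C(OC)OC)cc1
Why: Acid-catalysed transacetalisation of the 1,2-diol closes the five-membered 4-methoxybenzylidene acetal without touching the carbinol centre (the later C4), and the new acetal centre is irrelevant because step 2 destroys it.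

**Step 2**
Reactants: 2 (4S)-2-(4-methoxyphenyl)-4-vinyl-1,3-dioxolane
Product: 3 (2S)-2-[(4-methoxybenzyl)oxy]but-3-en-1-ol
Conditions: i-Bu2AlH (DIBAL-H), CH2Cl2, −78 → 0 °C; aq. KNaC4H4O6 (potassium sodium tartrate)
Reagents that add atoms: none
Why: Regioselective reductive acetal opening, in which the aluminium hydride coordinates the less hindered primary oxygen, that C–O bond ionises and hydride reduces the oxocarbenium ion, so the PMB group ends on the secondary oxygen and the primary alcohol is released.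

**Step 3**
Reactants: 3 (2S)-2-[(4-methoxybenzyl)oxy]but-3-en-1-ol; 4 ethyl (triphenylphosphoranylidene)acetate
Product: 6 ethyl (2E,4S)-4-[(4-methoxybenzyl)oxy]hexa-2,5-dienoate, via aldehyde 5 (not isolated)
Conditions: PhI(OAc)2, TEMPO (cat.), CH2Cl2, rt; then 4, rt
Reagents that add atoms: ethyl (triphenylphosphoranylidene)acetate (4), CCOC(=O)C=P(c1ccccc1)(c1ccccc1)c1ccccc1
Why: TEMPO/PhI(OAc)2 oxidation followed in the same flask by Wittig olefination with the stabilised ylide should give the E-enoate, and trapping the α-alkoxy-β,γ-unsaturated aldehyde as it forms under non-basic conditions guards against epimerisation or conjugation, so the C4 configuration is carried through.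

**Step 4**
Reactants: 6 ethyl (2E,4S)-4-[(4-methoxybenzyl)oxy]hexa-2,5-dienoate; 7 isopropylmagnesium chloride
Product: 9 ethyl (3S,4S)-3-isopropyl-4-[(4-methoxybenzyl)oxy]hex-5-enoate, via silyl ketene acetal 8 (not isolated)
Conditions: iPrMgCl (4 equiv), CuI (2 equiv), Me3SiCl (4 equiv), THF, −78 → −40 °C; aq. NH4Cl
Reagents that add atoms: isopropylmagnesium chloride (7), CC(C)[Mg]Cl
Why: Me3SiCl-accelerated conjugate addition of the magnesium cuprate iPr2CuMgCl to an E-γ-alkoxy enoate, in which the new centre (ring C5) is set anti to the C4 ether by 1,2-induction through a Felkin–Anh-type transition state (C4–O bond antiperiplanar to the incoming isopropyl group, C4–H in the enoate plane on the inside to minimise A1,3 strain), the silyl ketene acetal being hydrolysed at work-up.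

**Step 5**
Reactants: 9 ethyl (3S,4S)-3-isopropyl-4-[(4-methoxybenzyl)oxy]hex-5-enoate
Product: 10 (3S,4S)-N-methoxy-N-methyl-3-isopropyl-4-[(4-methoxybenzyl)oxy]hex-5-enamide
Conditions: MeNH(OMe)·HCl, iPrMgCl, THF, −20 → 0 °C
Reagents that add atoms: N,O-dimethylhydroxylamine hydrochloride, CNOC.Cl
Why: Direct aminolysis of the ethyl ester by the chloromagnesium amide of N,O-dimethylhydroxylamine (Weinreb amide formation), which does not involve either stereocentre.

**Step 6**
Reactants: 11 2-bromoprop-2-en-1-ol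
Product: 12 [(2-bromoprop-2-en-1-yl)oxy](tert-butyl)dimethylsilane
Conditions: TBSCl, imidazole, CH2Cl2, 0 °C → rt
Reagents that add atoms: tert-butyldimethylsilyl chloride, CC(C)(C)[Si](C)(C)Cl
Why: Standard imidazole-promoted silylation of a primary allylic alcohol.

**Step 7**
Reactants: 12 [(2-bromoprop-2-en-1-yl)oxy](tert-butyl)dimethylsilane; 10 (3S,4S)-N-methoxy-N-methyl-3-isopropyl-4-[(4-methoxybenzyl)oxy]hex-5-enamide
Product: 15 (5S,6S)-2-{[(tert-butyldimethylsilyl)oxy]methyl}-5-isopropyl-6-[(4-methoxybenzyl)oxy]octa-1,7-dien-3-one, via vinyllithium 13 (not isolated), via lithium hemiaminal alkoxide 14 (not isolated)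
Conditions: 12, t-BuLi (2 equiv per bromide), Et2O, −78 °C; then 10, −78 → −30 °C; cold aq. NH4Cl
Reagents that add atoms: none
Why: Bromine–lithium exchange gives the 2-lithioallyl silyl ether, which should add only once to the Weinreb amide because the chelated tetrahedral lithium alkoxide persists until the quench (Weinreb ketone synthesis), so the α-methylene ketone is released only at work-up and no stereocentre is affected.

**Step 8**
Reactants: 15 (5S,6S)-2-{[(tert-butyldimethylsilyl)oxy]methyl}-5-isopropyl-6-[(4-methoxybenzyl)oxy]octa-1,7-dien-3-one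
Product: 16 (4R,5S)-2-{[(tert-butyldimethylsilyl)oxy]methyl}-5-isopropyl-4-[(4-methoxybenzyl)oxy]cyclohex-2-en-1-one
Conditions: second-generation Hoveyda–Grubbs catalyst RuCl2(H2IMes)(=CH-C6H4-2-OiPr) (5 mol %), CH2Cl2 (0.005 M), reflux, argon purge
Reagents that add atoms: none
Why: Ring-closing olefin metathesis, in which the ruthenium carbene first exchanges onto the more accessible monosubstituted C4 vinyl group, the resulting alkylidene undergoes intramolecular [2+2] cycloaddition with the 1,1-disubstituted enone alkene, and cycloreversion of the ruthenacyclobutane expels ethene and forms C2=C3. The closest known reaction type is the ring-closing metathesis of α-methylene ketones with terminal alkenes to 2-substituted cyclohex-2-enones using phosphine-free second-generation ruthenium catalysts. The single ring closes in the six-membered mode by joining the two alkene termini across the C2–C1–C6–C5–C4–C3 tether, the endocyclic alkene being necessarily Z. No stereocentre is created and C4 and C5 are not involved, so both pass unchanged into 16 (the C4 letter changes only through priorities). The selectivity needed is cyclisation over intermolecular cross-metathesis and alkene migration, which should be secured by high dilution, by the reluctance of the electron-poor 1,1-disubstituted alkene to homodimerise, by the strain-free six-membered ring and by continuous removal of ethene.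

**Step 9**
Reactants: 16 (4R,5S)-2-{[(tert-butyldimethylsilyl)oxy]methyl}-5-isopropyl-4-[(4-methoxybenzyl)oxy]cyclohex-2-en-1-one
Product: 18 (4R,5R)-2-{[(tert-butyldimethylsilyl)oxy]methyl}-5-isopropyl-4-[(4-methoxybenzyl)oxy]-1-(trimethylsilyloxy)cyclohexa-1(6),2-diene, via lithium dienolate 17 (not isolated)
Conditions: LiN(iPr)2 (LDA), THF, −78 °C; then Me3SiCl, −78 → 0 °C
Reagents that add atoms: chlorotrimethylsilane, C[Si](C)(C)Cl
Why: Kinetic deprotonation of the enone at the α′ carbon C6 by the hindered amide base and O-silylation should give the cross-conjugated 2-silyloxy diene, the γ position C4 staying untouched at low temperature.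

**Step 10**
Reactants: 18 (4R,5R)-2-{[(tert-butyldimethylsilyl)oxy]methyl}-5-isopropyl-4-[(4-methoxybenzyl)oxy]-1-(trimethylsilyloxy)cyclohexa-1(6),2-diene
Product: 21 (4S,5R,6R)-2-{[(tert-butyldimethylsilyl)oxy]methyl}-6-hydroxy-5-isopropyl-4-[(4-methoxybenzyl)oxy]cyclohex-2-en-1-one, via silyloxy epoxide 19 (not isolated), via 6-silyloxy ketone 20 (not isolated)
Conditions: mCPBA, CH2Cl2, −20 → 0 °C; then 10 % aq. citric acid, THF, 0 °C
Reagents that add atoms: 3-chloroperoxybenzoic acid (mCPBA), O=C(OO)c1cccc(Cl)c1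
Why: Rubottom oxidation, in which the peracid epoxidises the electron-rich C1=C6 enol ether bond on the ring face opposite the cis-disposed C5 isopropyl and C4 PMB-oxy groups, the silyloxy epoxide opens with 1,4-silyl shift and mild acid removes the trimethylsilyl group, so the new C6–O bond should be trans to the C5 isopropyl group.

**Step 11**
Reactants: 22 (tert-butyldimethylsilyloxy)acetaldehyde; 23 ethyl 2-(triphenylphosphoranylidene)propanoate
Product: 24 ethyl (2E)-4-[(tert-butyldimethylsilyl)oxy]-2-methylbut-2-enoate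
Conditions: CH2Cl2, 0 °C → rt
Reagents that add atoms: ethyl 2-(triphenylphosphoranylidene)propanoate (23), CCOC(=O)C(C)=P(c1ccccc1)(c1ccccc1)c1ccccc1
Why: Wittig olefination of an aldehyde with an α-methyl stabilised ylide, a reaction class that reliably gives the trisubstituted E-enoate.

**Step 12**
Reactants: 24 ethyl (2E)-4-[(tert-butyldimethylsilyl)oxy]-2-methylbut-2-enoate
Product: 25 (2E)-4-[(tert-butyldimethylsilyl)oxy]-2-methylbut-2-enoic acid
Conditions: LiOH, THF/MeOH/H2O, rt; then dilute HCl to pH 4, 0 °C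
Reagents that add atoms: lithium hydroxide (LiOH), [Li+].[OH-]
Why: Saponification of the ethyl ester under conditions that a primary TBS ether and the E-alkene tolerate, followed by brief cold acidification to release the acid.

**Step 13**
Reactants: 25 (2E)-4-[(tert-butyldimethylsilyl)oxy]-2-methylbut-2-enoic acid; 21 (4S,5R,6R)-2-{[(tert-butyldimethylsilyl)oxy]methyl}-6-hydroxy-5-isopropyl-4-[(4-methoxybenzyl)oxy]cyclohex-2-en-1-one
Product: 27 (4S,5S,6R)-6-{[(2E)-4-(tert-butyldimethylsilyloxy)-2-methylbut-2-enoyl]oxy}-2-{[(tert-butyldimethylsilyl)oxy]methyl}-5-isopropyl-4-[(4-methoxybenzyl)oxy]cyclohex-2-en-1-one, via mixed anhydride 26 (not isolated)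
Conditions: 25, 2,4,6-Cl3C6H2COCl, Et3N, toluene, rt; then 21, DMAP, rt
Reagents that add atoms: none
Why: Yamaguchi esterification, in which DMAP attacks the mixed anhydride at the less hindered enoyl carbonyl and the acylpyridinium ion acylates the hindered secondary C6 alcohol with retention because the C6–O bond is not broken.

**Step 14**
Reactants: 27 (4S,5S,6R)-6-{[(2E)-4-(tert-butyldimethylsilyloxy)-2-methylbut-2-enoyl]oxy}-2-{[(tert-butyldimethylsilyl)oxy]methyl}-5-isopropyl-4-[(4-methoxybenzyl)oxy]cyclohex-2-en-1-one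
Product: 28 (4S,5S,6R)-6-{[(2E)-4-(tert-butyldimethylsilyloxy)-2-methylbut-2-enoyl]oxy}-2-{[(tert-butyldimethylsilyl)oxy]methyl}-4-hydroxy-5-isopropylcyclohex-2-en-1-one
Conditions: DDQ, CH2Cl2/pH 7 buffer (KH2PO4/Na2HPO4), 0 °C → rt
Reagents that add atoms: none
Why: Oxidative PMB ether cleavage by DDQ (benzylic hydride abstraction, then hydrolysis of the oxocarbenium ion), which leaves silyl ethers, esters and the enone untouched, while the trans-1,3 relationship of the C4 hydroxyl and the C6 ester disfavours acyl migration.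

**Step 15**
Reactants: 28 (4S,5S,6R)-6-{[(2E)-4-(tert-butyldimethylsilyloxy)-2-methylbut-2-enoyl]oxy}-2-{[(tert-butyldimethylsilyl)oxy]methyl}-4-hydroxy-5-isopropylcyclohex-2-en-1-one
Product: 29 (4S,5S,6R)-6-{[(2E)-4-(tert-butyldimethylsilyloxy)-2-methylbut-2-enoyl]oxy}-2-{[(tert-butyldimethylsilyl)oxy]methyl}-5-isopropyl-4-(propanoyloxy)cyclohex-2-en-1-one
Conditions: (EtCO)2O, pyridine, DMAP (cat.), CH2Cl2, 0 °C → rt
Reagents that add atoms: propanoic anhydride, CCC(=O)OC(=O)CC
Why: DMAP-catalysed acylation of the secondary allylic C4 alcohol, the only free hydroxyl in the molecule.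

**Step 16**
Reactants: 29 (4S,5S,6R)-6-{[(2E)-4-(tert-butyldimethylsilyloxy)-2-methylbut-2-enoyl]oxy}-2-{[(tert-butyldimethylsilyl)oxy]methyl}-5-isopropyl-4-(propanoyloxy)cyclohex-2-en-1-one
Product: 30 (4S,5S,6R)-6-{[(2E)-4-hydroxy-2-methylbut-2-enoyl]oxy}-2-(hydroxymethyl)-5-isopropyl-4-(propanoyloxy)cyclohex-2-en-1-one (CNP0285949.1)
Conditions: HF·pyridine, pyridine, THF, 0 °C → rt
Reagents that add atoms: none
Why: Fluoride-mediated cleavage of both primary TBS ethers with buffered HF·pyridine, mildly acidic conditions that avoid base-induced acyl migration or elimination of the C4 and C6 acyloxy groups.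

**Compound list**
1 | (S)-but-3-ene-1,2-diol | C=C[C@H](O)CO | starting material
2 | (4S)-2-(4-methoxyphenyl)-4-vinyl-1,3-dioxolane (acetal epimers) | C=C[C@H]1COC(c2ccc(OC)cc2)O1 | intermediate
3 | (2S)-2-[(4-methoxybenzyl)oxy]but-3-en-1-ol | C=C[C@H](OCc1ccc(OC)cc1)CO | intermediate
4 | ethyl (triphenylphosphoranylidene)acetate | CCOC(=O)C=P(c1ccccc1)(c1ccccc1)c1ccccc1 | starting material
5 | (2S)-2-[(4-methoxybenzyl)oxy]but-3-enal | C=C[C@H](OCc1ccc(OC)cc1)C=O | intermediate
6 | ethyl (2E,4S)-4-[(4-methoxybenzyl)oxy]hexa-2,5-dienoate | C=C[C@H](OCc1ccc(OC)cc1)/C=C/C(=O)OCC | intermediate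
7 | isopropylmagnesium chloride | CC(C)[Mg]Cl | starting material
8 | (3R,4S)-1-ethoxy-3-isopropyl-4-[(4-methoxybenzyl)oxy]-1-(trimethylsilyloxy)hexa-1,5-diene (silyl ketene acetal, alkene geometry undefined) | C=C[C@H](OCc1ccc(OC)cc1)[C@H](C(C)C)C=C(OCC)O[Si](C)(C)C | intermediate
9 | ethyl (3S,4S)-3-isopropyl-4-[(4-methoxybenzyl)oxy]hex-5-enoate | C=C[C@H](OCc1ccc(OC)cc1)[C@H](C(C)C)CC(=O)OCC | intermediate
10 | (3S,4S)-N-methoxy-N-methyl-3-isopropyl-4-[(4-methoxybenzyl)oxy]hex-5-enamide | C=C[C@H](OCc1ccc(OC)cc1)[C@H](C(C)C)CC(=O)N(C)OC | intermediate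
11 | 2-bromoprop-2-en-1-ol | C=C(Br)CO | starting material
12 | [(2-bromoprop-2-en-1-yl)oxy](tert-butyl)dimethylsilane | C=C(Br)CO[Si](C)(C)C(C)(C)C | intermediate
13 | [3-(tert-butyldimethylsilyloxy)prop-1-en-2-yl]lithium | [Li]C(=C)CO[Si](C)(C)C(C)(C)C | intermediate
14 | lithium alkoxide of the tetrahedral adduct of 13 and 10 (new centre undefined) | C=C[C@H](OCc1ccc(OC)cc1)[C@H](C(C)C)CC(O[Li])(N(C)OC)C(=C)CO[Si](C)(C)C(C)(C)C | intermediate
15 | (5S,6S)-2-{[(tert-butyldimethylsilyl)oxy]methyl}-5-isopropyl-6-[(4-methoxybenzyl)oxy]octa-1,7-dien-3-one | C=C[C@H](OCc1ccc(OC)cc1)[C@H](C(C)C)CC(=O)C(=C)CO[Si](C)(C)C(C)(C)C | intermediate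
16 | (4R,5S)-2-{[(tert-butyldimethylsilyl)oxy]methyl}-5-isopropyl-4-[(4-methoxybenzyl)oxy]cyclohex-2-en-1-one | COc1ccc(CO[C@H]2C=C(CO[Si](C)(C)C(C)(C)C)C(=O)C[C@H]2C(C)C)cc1 | intermediate
17 | lithium (4R,5R)-dienolate of 16 (C1–OLi, C1=C6, C2=C3) | COc1ccc(CO[C@H]2C=C(CO[Si](C)(C)C(C)(C)C)C(O[Li])=C[C@H]2C(C)C)cc1 | intermediate
18 | (4R,5R)-2-{[(tert-butyldimethylsilyl)oxy]methyl}-5-isopropyl-4-[(4-methoxybenzyl)oxy]-1-(trimethylsilyloxy)cyclohexa-1(6),2-diene | COc1ccc(CO[C@H]2C=C(CO[Si](C)(C)C(C)(C)C)C(O[Si](C)(C)C)=C[C@H]2C(C)C)cc1 | intermediate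
19 | (1R,4S,5S,6R)-C1–C6 epoxide of 18, epoxide oxygen anti to the C5 isopropyl group | COc1ccc(CO[C@H]2C=C(CO[Si](C)(C)C(C)(C)C)[C@]3(O[Si](C)(C)C)O[C@@H]3[C@H]2C(C)C)cc1 | intermediate
20 | (4S,5S,6R)-2-{[(tert-butyldimethylsilyl)oxy]methyl}-5-isopropyl-4-[(4-methoxybenzyl)oxy]-6-(trimethylsilyloxy)cyclohex-2-en-1-one | COc1ccc(CO[C@H]2C=C(CO[Si](C)(C)C(C)(C)C)C(=O)[C@H](O[Si](C)(C)C)[C@H]2C(C)C)cc1 | intermediate
21 | (4S,5R,6R)-2-{[(tert-butyldimethylsilyl)oxy]methyl}-6-hydroxy-5-isopropyl-4-[(4-methoxybenzyl)oxy]cyclohex-2-en-1-one | COc1ccc(CO[C@H]2C=C(CO[Si](C)(C)C(C)(C)C)C(=O)[C@H](O)[C@H]2C(C)C)cc1 | intermediate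
22 | (tert-butyldimethylsilyloxy)acetaldehyde | CC(C)(C)[Si](C)(C)OCC=O | starting material
23 | ethyl 2-(triphenylphosphoranylidene)propanoate | CCOC(=O)C(C)=P(c1ccccc1)(c1ccccc1)c1ccccc1 | starting material
24 | ethyl (2E)-4-[(tert-butyldimethylsilyl)oxy]-2-methylbut-2-enoate | CCOC(=O)/C(C)=C/CO[Si](C)(C)C(C)(C)C | intermediate
25 | (2E)-4-[(tert-butyldimethylsilyl)oxy]-2-methylbut-2-enoic acid | OC(=O)/C(C)=C/CO[Si](C)(C)C(C)(C)C | intermediate
26 | mixed anhydride of 25 with 2,4,6-trichlorobenzoic acid | O=C(OC(=O)/C(C)=C/CO[Si](C)(C)C(C)(C)C)c1c(Cl)cc(Cl)cc1Cl | intermediate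
27 | (4S,5S,6R)-6-{[(2E)-4-(tert-butyldimethylsilyloxy)-2-methylbut-2-enoyl]oxy}-2-{[(tert-butyldimethylsilyl)oxy]methyl}-5-isopropyl-4-[(4-methoxybenzyl)oxy]cyclohex-2-en-1-one | COc1ccc(CO[C@H]2C=C(CO[Si](C)(C)C(C)(C)C)C(=O)[C@H](OC(=O)/C(C)=C/CO[Si](C)(C)C(C)(C)C)[C@H]2C(C)C)cc1 | intermediate
28 | (4S,5S,6R)-6-{[(2E)-4-(tert-butyldimethylsilyloxy)-2-methylbut-2-enoyl]oxy}-2-{[(tert-butyldimethylsilyl)oxy]methyl}-4-hydroxy-5-isopropylcyclohex-2-en-1-one | O[C@H]1C=C(CO[Si](C)(C)C(C)(C)C)C(=O)[C@H](OC(=O)/C(C)=C/CO[Si](C)(C)C(C)(C)C)[C@H]1C(C)C | intermediate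
29 | (4S,5S,6R)-6-{[(2E)-4-(tert-butyldimethylsilyloxy)-2-methylbut-2-enoyl]oxy}-2-{[(tert-butyldimethylsilyl)oxy]methyl}-5-isopropyl-4-(propanoyloxy)cyclohex-2-en-1-one | CCC(=O)O[C@H]1C=C(CO[Si](C)(C)C(C)(C)C)C(=O)[C@H](OC(=O)/C(C)=C/CO[Si](C)(C)C(C)(C)C)[C@H]1C(C)C | intermediate
30 | (4S,5S,6R)-6-{[(2E)-4-hydroxy-2-methylbut-2-enoyl]oxy}-2-(hydroxymethyl)-5-isopropyl-4-(propanoyloxy)cyclohex-2-en-1-one | CCC(=O)O[C@H]1C=C(CO)C(=O)[C@H](OC(=O)/C(C)=C/CO)[C@H]1C(C)C | target

**Step count**
Total: 16 steps. Longest linear sequence: 13 steps (steps 1–5, 7–10 and 13–16, from 1 to 30).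

**Steps most likely to fail**

Step 4. The 1,2-induction may be weak, because the vinyl group on C4 offers less steric differentiation than the alkyl groups of the usual γ-alkoxy enoates, so the cuprate could attack both faces of the enoate. The fallback places the addition under auxiliary control; it leaves the route at 6 and returns at 10. Ester 6 would be saponified (LiOH, THF/H2O, 0 °C) to (2E,4S)-4-[(4-methoxybenzyl)oxy]hexa-2,5-dienoic acid F1. The acid would be activated as the mixed pivalic anhydride F2 (t-BuCOCl, Et3N, THF, −20 °C) and coupled with lithiated (R)-4-phenyloxazolidin-2-one to the N-enoyl imide F3. Addition of iPrMgCl/CuBr·SMe2 (THF, −40 °C) to the magnesium-chelated syn-s-cis imide should occur on the face opposite the phenyl group, the same face the C4 ether favours (matched pair), to give the conjugate adduct F4. LiOH/H2O2 would then release the auxiliary and (3S,4S)-3-isopropyl-4-[(4-methoxybenzyl)oxy]hex-5-enoic acid F5, which is coupled with MeNH(OMe)·HCl (EDC·HCl, N-methylmorpholine) to Weinreb amide 10.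

Step 8. The metathesis may stall after loading onto the hindered C4 vinyl group, or drift into intermolecular cross-metathesis and alkene migration, because the electron-poor 1,1-disubstituted enone alkene engages slowly. The fallback keeps the same C2=C3 closure but runs it at the alcohol oxidation level; it leaves at 15 and returns at 16. Luche reduction of 15 (NaBH4, CeCl3·7H2O, MeOH, −40 °C) would give the dienol F6 as a mixture of carbinol epimers. Its electron-richer allylic-alcohol alkene should close readily with the second-generation Grubbs catalyst RuCl2(H2IMes)(PCy3)(=CHPh) in refluxing CH2Cl2 to the cyclohexenol F7, and MnO2 (CH2Cl2, rt) would oxidise the allylic alcohol to enone 16.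

Step 10. The epoxidation–rearrangement may lose regio- or face control. The silyloxy epoxide can ionise to a delocalised allyl cation, and the 3-chlorobenzoic acid formed can protodesilylate the dienol ether back to 16. The fallback hydroxylates the enolate directly and bypasses the silyl dienol ether; it leaves at 16 and returns at 21. Deprotonation with NaN(SiMe3)2 (THF, −78 °C) would give the sodium dienolate F8, which is oxidised with 2-(phenylsulfonyl)-3-phenyloxaziridine at −78 °C, again on the face opposite the C5 isopropyl group, to hydroxy ketone 21.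

**Further compounds**
F1 | step 4 | (2E,4S)-4-[(4-methoxybenzyl)oxy]hexa-2,5-dienoic acid | C=C[C@H](OCc1ccc(OC)cc1)/C=C/C(=O)O
F2 | step 4 | mixed anhydride of F1 with pivalic acid | C=C[C@H](OCc1ccc(OC)cc1)/C=C/C(=O)OC(=O)C(C)(C)C
F3 | step 4 | (4R)-3-{(2E,4S)-4-[(4-methoxybenzyl)oxy]hexa-2,5-dienoyl}-4-phenyloxazolidin-2-one | C=C[C@H](OCc1ccc(OC)cc1)/C=C/C(=O)N1[C@H](c2ccccc2)COC1=O
F4 | step 4 | (4R)-3-{(3S,4S)-3-isopropyl-4-[(4-methoxybenzyl)oxy]hex-5-enoyl}-4-phenyloxazolidin-2-one | C=C[C@H](OCc1ccc(OC)cc1)[C@H](C(C)C)CC(=O)N1[C@H](c2ccccc2)COC1=O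
F5 | step 4 | (3S,4S)-3-isopropyl-4-[(4-methoxybenzyl)oxy]hex-5-enoic acid | C=C[C@H](OCc1ccc(OC)cc1)[C@H](C(C)C)CC(=O)O
F6 | step 8 | (5S,6S)-2-{[(tert-butyldimethylsilyl)oxy]methyl}-5-isopropyl-6-[(4-methoxybenzyl)oxy]octa-1,7-dien-3-ol (C3 epimers) | C=C[C@H](OCc1ccc(OC)cc1)[C@H](C(C)C)CC(O)C(=C)CO[Si](C)(C)C(C)(C)C
F7 | step 8 | 2-{[(tert-butyldimethylsilyl)oxy]methyl}-5-isopropyl-4-[(4-methoxybenzyl)oxy]cyclohex-2-en-1-ol (C1 epimers, C4 and C5 as in 16) | COc1ccc(CO[C@H]2C=C(CO[Si](C)(C)C(C)(C)C)C(O)C[C@H]2C(C)C)cc1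
F8 | step 10 | sodium dienolate of 16 (C1–ONa, C1=C6, C2=C3) | COc1ccc(CO[C@H]2C=C(CO[Si](C)(C)C(C)(C)C)C(O[Na])=C[C@H]2C(C)C)cc1
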